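**Plan**

Cuts (labdane numbering): first C12–C13 (acyl cross-coupling) and the two angelate O–acyl bonds. Then, in one move, the ring-fusion bond C5–C10 and C8–C9, which opens rings A and B to one open chain. The chain is cut at C7=C8, C5=C6, C11=C12 and C3–C4.
Enabling feature: in ring B the C17 formyl group is conjugated with C7=C8, so C5 is the δ-acceptor end of a C5=C6–C7=C8–CHO dienal, while C9 and C10 are the β- and γ-carbons of the C12 ketone. With C12 masked as a ketene dithioacetal, C10=C9–C11=C12(SEt)2, C10 is a donor and C9 a latent acceptor, so both new bonds are polarity-matched.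
Forward order: geranyl acetate (C1–C3, C9–C11, C20, E alkene) → C3 aldehyde → C2–O → prenylboration (C4, C5, C18, C19) → acetonide → C12 by Peterson olefination → C6–C8 and C17 by metathesis and Wittig reaction → rings A and B closed together → hydrolysis, bis-angeloylation, coupling with the C13–C16 stannane.
Stereochemistry: C2 comes from enamine catalysis and C3 from substrate-controlled allylboration. C5, C9 and C10 are relayed in the key step from C2/C3 (chair tether clamped by the acetonide) and from the E geometry of C9=C10. The three Z alkenes come from angelic acid and a (Z)-β-stannyl enoate.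

Key step: step 12

Assumption: atoms are numbered as in labdanes (decalin C1–C10, side chain C11–C16, formyl C17, gem-dimethyl C18/C19, angular methyl C20), and the catalyst enantiomer of step 2 is taken to be the one that gives the 2R aldehyde, both antipodes being sold.

**Route**

Step 1
Reactants: 1 geranyl acetate
Product: 3 (2E)-3-methyl-6-oxohex-2-en-1-yl acetate, via secondary ozonide 2 (not isolated)
Conditions: O3 (1 equiv, Sudan Red 7B end-point), CH2Cl2, −78 °C; then Me2S, −78 °C → rt
Reagents that add atoms: ozone, [O-][O+]=O
Why: Chemoselective ozonolysis: the remote trisubstituted alkene is much more electron-rich than the alkene that carries the allylic acetate, so one equivalent of ozone cleaves only the isopropylidene end, reductive work-up of the ozonide gives the aldehyde, and the E alkene (later C9=C10) is kept.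

Step 2
Reactants: 3 (2E)-3-methyl-6-oxohex-2-en-1-yl acetate
Product: 4 (2E,5R)-3-methyl-6-oxo-5-[(2,2,6,6-tetramethylpiperidin-1-yl)oxy]hex-2-en-1-yl acetate
Conditions: TEMPO (1.2 equiv), CuCl2 (10 mol %), 5-benzyl-2-tert-butyl-3-methylimidazolidin-4-one·TFA (single enantiomer, 20 mol %), air, acetone, −10 °C
Reagents that add atoms: TEMPO, CC1(C)CCCC(C)(C)N1[O]
Why: Enantioselective α-oxyamination of an aldehyde by enamine catalysis with a copper co-catalyst (known reaction type): the benzyl and tert-butyl groups of the catalyst cover one face of the E-enamine, TEMPO is delivered to the open face and sets C2 as R, and the bulky adduct does not enolise readily.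

Step 3
Reactants: 4 α-oxyaminated aldehyde; 5 prenylboronic acid pinacol ester
Product: 7 (2E,5R,6S)-6-hydroxy-3,7,7-trimethyl-5-[(2,2,6,6-tetramethylpiperidin-1-yl)oxy]nona-2,8-dien-1-yl acetate, via pinacol borate 6 (not isolated)
Conditions: 5 (1.5 equiv), (PhO)2P(O)OH (10 mol %), toluene, 0 °C → rt; then aq NaHCO3
Reagents that add atoms: none
Why: Allylboration: the prenyl boronate reacts at its γ-carbon through a closed six-membered chair transition state, which builds the quaternary C4 with its vinyl group, and the pseudo-axial (Z) methyl group of the reagent forces the aldehyde into the dipole-minimised conformer with C2–O anti to C=O, so that the 2,3-anti (erythro) alcohol, C3 = S, should predominate.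

Step 4
Reactants: 7 homoallylic alcohol
Product: 8 (2E,5R,6S)-5,6-dihydroxy-3,7,7-trimethylnona-2,8-dien-1-yl acetate
Conditions: Zn dust, AcOH/THF/H2O (3:1:1), 60 °C
Reagents that add atoms: none
Why: Reductive N–O cleavage of a TEMPO adduct with zinc in acetic acid, a standard unmasking that leaves both carbinol centres, the alkenes and the acetate untouched.

Step 5
Reactants: 8 erythro diol
Product: 9 (2E)-4-[(4R,5S)-2,2-dimethyl-5-(2-methylbut-3-en-2-yl)-1,3-dioxolan-4-yl]-3-methylbut-2-en-1-yl acetate
Conditions: 2,2-dimethoxypropane, PPTS (cat.), CH2Cl2, rt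
Reagents that add atoms: 2,2-dimethoxypropane, COC(C)(C)OC
Why: Acid-catalysed transketalisation of the only 1,2-diol; the erythro diol gives the cis-4,5-disubstituted dioxolane, a temporary ring that holds C1 and C4 gauche as ring A will need them.

Step 6
Reactants: 9 acetonide acetate
Product: 10 (2E)-4-[(4R,5S)-2,2-dimethyl-5-(2-methylbut-3-en-2-yl)-1,3-dioxolan-4-yl]-3-methylbut-2-en-1-ol
Conditions: K2CO3 (cat.), MeOH, 0 °C → rt
Reagents that add atoms: none
Why: Base-catalysed transesterification (methanolysis) of a primary acetate; ketal and alkenes are inert to carbonate in methanol.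

Step 7
Reactants: 10 allylic alcohol
Product: 11 (2E)-4-[(4R,5S)-2,2-dimethyl-5-(2-methylbut-3-en-2-yl)-1,3-dioxolan-4-yl]-3-methylbut-2-enal
Conditions: MnO2 (excess), CH2Cl2, rt
Reagents that add atoms: none
Why: MnO2 oxidation, selective for allylic alcohols and known to keep the E geometry of geraniol-type substrates.

Step 8
Reactants: 12 bis(ethylthio)methane
Product: 13 [bis(ethylthio)methyl]trimethylsilane
Conditions: n-BuLi, THF, −20 °C; then Me3SiCl, −78 °C → rt
Reagents that add atoms: chlorotrimethylsilane, C[Si](C)(C)Cl
Why: Deprotonation of a formaldehyde dithioacetal followed by C-silylation, the standard entry to Peterson reagents for ketene dithioacetals.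

Step 9
Reactants: 11 enal; 13 [bis(ethylthio)methyl]trimethylsilane
Product: 14 (4R,5S)-4-[(2E)-5,5-bis(ethylthio)-2-methylpenta-2,4-dien-1-yl]-2,2-dimethyl-5-(2-methylbut-3-en-2-yl)-1,3-dioxolane
Conditions: 13, n-BuLi, THF, −78 → 0 °C; then 11, −78 °C → rt; H2O
Reagents that add atoms: none
Why: Peterson olefination: the sulfur- and silicon-stabilised carbanion adds 1,2 to the enal and the β-silyl alkoxide loses Me3SiOLi on warming, which gives the vinylketene dithioacetal without touching the C9=C10 geometry or the stereocentres.

Step 10
Reactants: 14 vinylketene dithioacetal; 15 (E)-crotonaldehyde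
Product: 16 (2E)-4-{(4S,5R)-5-[(2E)-5,5-bis(ethylthio)-2-methylpenta-2,4-dien-1-yl]-2,2-dimethyl-1,3-dioxolan-4-yl}-4-methylpent-2-enal
Conditions: 15 (5 equiv), second-generation Hoveyda–Grubbs catalyst RuCl2(H2IMes)(=CH-C6H4-2-OiPr) (10 mol %), CH2Cl2, 40 °C
Reagents that add atoms: none
Why: Olefin cross-metathesis: only the monosubstituted vinyl group can enter the catalytic cycle (all other alkenes are trisubstituted), thioethers are tolerated by the chelated ruthenium catalyst, and the conjugated product forms as the E isomer.

Step 11
Reactants: 16 enal; 17 (triphenylphosphoranylidene)acetaldehyde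
Product: 18 (2E,4E)-6-{(4S,5R)-5-[(2E)-5,5-bis(ethylthio)-2-methylpenta-2,4-dien-1-yl]-2,2-dimethyl-1,3-dioxolan-4-yl}-6-methylhepta-2,4-dienal
Conditions: 17 (1.1 equiv), toluene, 80 °C
Reagents that add atoms: none
Why: Wittig reaction of a stabilised ylide (two-carbon homologation of an enal), E-selective; a small excess of ylide limits a second homologation, and the neutral medium spares the acid-sensitive ketene dithioacetal.

Step 12
Reactants: 18 dienal vinylketene dithioacetal
Product: 20 12,12-bis(ethylthio)-2α,3α-(isopropylidenedioxy)-13,14,15,16-tetranorlabda-7,11-dien-17-al (5R,9R,10S), via Diels–Alder adduct 19 (not isolated)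
Conditions: Me2AlCl (1.5 equiv), CH2Cl2 (0.005 M), −78 → −20 °C; aq potassium sodium tartrate; then DBU (0.2 equiv), CH2Cl2, rt
Reagents that add atoms: none
Why: Proposed new method: Me2AlCl binds the C17 aldehyde and makes C5 the δ-electrophilic end of the dienal while the two sulfur atoms push electron density through C12=C11–C9=C10 to C10, so C10 attacks C5 and the aluminium dienolate closes from C8 onto C9 of the dithio-stabilised allyl cation, which amounts to an intramolecular inverse-electron-demand Diels–Alder reaction (diene C5=C6–C7=C8, dienophile C9=C10) that may be concerted and asynchronous or stepwise. The closest known reaction types are the intramolecular 1,6-addition of allylsilanes to conjugated dienones, the all-carbon inverse-demand Diels–Alder reactions in which the remote double bond of a dienamine is the dienophile, and the Lewis-acid-promoted intramolecular Diels–Alder reaction of 1,7,9-decatrienes. Ring A closes 6-exo-trig at C5 (bond C5–C10, four-atom tether C1–C4 in a chair) and ring B closes 6-(enolexo)-exo-trig at C9 (bond C8–C9); attack at C7, C11 or C17 would need eight- to ten-membered rings containing E alkenes, and the zwitterion has no proton to lose because C10 is quaternary, so it can only close or revert. C5 and C10 are controlled by the chair tether, which keeps the C2–O bond equatorial because the other chair would set it 1,3-diaxial to both the C10 methyl and a C4 methyl group, and by the endo arrangement in which the cationic C9–C11–C12 arm lies over the dienolate and leads to the trans fusion (10β-methyl, 5α-H); C9 is controlled by the E geometry of C9=C10 (methyl cis to C11), transferred suprafacially or, in the stepwise limit, by C11 taking the equatorial site, both giving 9β-C11; C8 is set (CHO β, from the E C7=C8 bond) and then erased. The step needs periselectivity, because the vinylketene dithioacetal is itself a diene; both of its termini (C10 and C12) are disubstituted, so its s-cis form is blocked, the acetonide pre-folds the tether, and high dilution suppresses intermolecular addition to the aldehyde. DBU then moves C6=C7 into conjugation (C7=C8) through the dienolate, which cannot affect C9 because H9 is not vinylogously acidic.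

Step 13
Reactants: 20 tricyclic enal ketene dithioacetal
Product: 21 S-ethyl 2α,3α-dihydroxy-17-oxo-13,14,15,16-tetranorlabd-7-ene-12-thioate
Conditions: TFA/H2O/THF (1:1:4), 0 °C → rt, N2 sparge
Reagents that add atoms: water, O
Why: Classical acid hydrolysis of a ketene dithioacetal (C11 protonation, addition of water to the dithiocarbenium ion, loss of EtSH) stops at the S-ethyl thioester, and the same aqueous acid cleaves the dioxolane, so both helpers leave in one operation while the volatile thiol is swept out before it can add to the enal.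

Step 14
Reactants: 21 diol thioester; 22 angelic acid
Product: 24 S-ethyl 2α,3α-bis(angeloyloxy)-17-oxo-13,14,15,16-tetranorlabd-7-ene-12-thioate, via mixed anhydride 23 (not isolated)
Conditions: 22 (8 equiv), 2,4,6-trichlorobenzoyl chloride (8 equiv), Et3N (8 equiv), toluene, rt; then 21, 80 °C
Reagents that add atoms: 2,4,6-trichlorobenzoyl chloride, O=C(Cl)c1c(Cl)cc(Cl)cc1Cl (its atoms stay in 23 only)
Why: Yamaguchi-type mixed-anhydride esterification run without a nucleophilic catalyst, the established way to transfer an angeloyl group without Z to E isomerisation; excess reagent and heat should acylate the equatorial 2-OH and then the hindered axial 3-OH, with no change at either carbinol centre.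

Step 15
Reactants: 25 methyl but-2-ynoate
Product: 26 methyl (2Z)-3-(tributylstannyl)but-2-enoate
Conditions: Bu3SnH, LDA, THF, 0 °C; CuSPh (monovalent copper), −20 °C; 25, −78 → −48 °C, 4 h; then MeOH
Reagents that add atoms: tributyltin hydride, CCCC[SnH](CCCC)CCCC
Why: Stannylcupration of an alkynoate: without a proton source at −48 °C the first syn adduct equilibrates to the ester-chelated isomer, so protonation gives the (Z)-β-stannyl enoate with tin cis to the ester.

Step 16
Reactants: 24 bis-angelate thioester; 26 (Z)-stannyl enoate
Product: 27 methyl (13Z)-2α,3α-bis(angeloyloxy)-12,17-dioxolabda-7,13-dien-15-oate (target, 2R,3S,5R,9R,10S)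
Conditions: 26 (1.5 equiv), Pd2(dba)3 (5 mol %), P(2-furyl)3 (20 mol %), CuOP(O)Ph2 (1.5 equiv, monovalent copper), THF, 45 °C, dark
Reagents that add atoms: none
Why: Liebeskind–Srogl-type ketone synthesis from a thioester and a vinylstannane: zerovalent palladium inserts into the acyl–sulfur bond, the copper phosphinate takes up the thiolate and the tin, and the neutral conditions tolerate the enal and the three esters and transfer the alkenyl group with retention, which sets the 13Z geometry.

**Compound list**

1 | geranyl acetate | CC(C)=CCC/C(C)=C/COC(C)=O | starting material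
2 | secondary ozonide of the remote alkene of 1 | CC1(C)OOC(CC/C(C)=C/COC(C)=O)O1 | intermediate
3 | (2E)-3-methyl-6-oxohex-2-en-1-yl acetate | O=CCC/C(C)=C/COC(C)=O | intermediate
4 | (2E,5R)-3-methyl-6-oxo-5-[(2,2,6,6-tetramethylpiperidin-1-yl)oxy]hex-2-en-1-yl acetate | O=C[C@H](ON1C(C)(C)CCCC1(C)C)C/C(C)=C/COC(C)=O | intermediate
5 | prenylboronic acid pinacol ester | CC(C)=CCB1OC(C)(C)C(C)(C)O1 | starting material
6 | pinacol borate of 7 | C=CC(C)(C)[C@H](OB1OC(C)(C)C(C)(C)O1)[C@H](ON1C(C)(C)CCCC1(C)C)C/C(C)=C/COC(C)=O | intermediate
7 | (2E,5R,6S)-6-hydroxy-3,7,7-trimethyl-5-[(2,2,6,6-tetramethylpiperidin-1-yl)oxy]nona-2,8-dien-1-yl acetate | C=CC(C)(C)[C@H](O)[C@H](ON1C(C)(C)CCCC1(C)C)C/C(C)=C/COC(C)=O | intermediate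
8 | (2E,5R,6S)-5,6-dihydroxy-3,7,7-trimethylnona-2,8-dien-1-yl acetate | C=CC(C)(C)[C@H](O)[C@H](O)C/C(C)=C/COC(C)=O | intermediate
9 | (2E)-4-[(4R,5S)-2,2-dimethyl-5-(2-methylbut-3-en-2-yl)-1,3-dioxolan-4-yl]-3-methylbut-2-en-1-yl acetate | C=CC(C)(C)[C@@H]1OC(C)(C)O[C@@H]1C/C(C)=C/COC(C)=O | intermediate
10 | allylic alcohol from 9 | C=CC(C)(C)[C@@H]1OC(C)(C)O[C@@H]1C/C(C)=C/CO | intermediate
11 | (E)-enal from 10 | C=CC(C)(C)[C@@H]1OC(C)(C)O[C@@H]1C/C(C)=C/C=O | intermediate
12 | bis(ethylthio)methane | CCSCSCC | starting material
13 | [bis(ethylthio)methyl]trimethylsilane | CCSC(SCC)[Si](C)(C)C | intermediate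
14 | vinylketene diethyl dithioacetal with the C5 vinyl group | C=CC(C)(C)[C@@H]1OC(C)(C)O[C@@H]1C/C(C)=C/C=C(SCC)SCC | intermediate
15 | (E)-crotonaldehyde | C/C=C/C=O | starting material
16 | (E)-enal (C7 aldehyde) from cross-metathesis | O=C/C=C/C(C)(C)[C@@H]1OC(C)(C)O[C@@H]1C/C(C)=C/C=C(SCC)SCC | intermediate
17 | (triphenylphosphoranylidene)acetaldehyde | O=CC=P(c1ccccc1)(c1ccccc1)c1ccccc1 | starting material
18 | (E,E)-dienal vinylketene dithioacetal, precursor of the key step | O=C/C=C/C=C/C(C)(C)[C@@H]1OC(C)(C)O[C@@H]1C/C(C)=C/C=C(SCC)SCC | intermediate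
19 | Diels–Alder adduct, trans-decalin with C6=C7 and 8β-CHO (8S) | CC1(C)O[C@@H]2[C@H](O1)C[C@]3(C)[C@@H](C=C(SCC)SCC)[C@@H](C=O)C=C[C@H]3C2(C)C | intermediate
20 | conjugated C7=C8 enal, acetonide and ketene dithioacetal in place | CC1(C)O[C@@H]2[C@H](O1)C[C@]3(C)[C@@H](C=C(SCC)SCC)C(C=O)=CC[C@H]3C2(C)C | intermediate
21 | S-ethyl 2α,3α-dihydroxy-17-oxo-13,14,15,16-tetranorlabd-7-ene-12-thioate | O[C@@H]1[C@H](O)C[C@]2(C)[C@@H](CC(=O)SCC)C(C=O)=CC[C@H]2C1(C)C | intermediate
22 | angelic acid, (Z)-2-methylbut-2-enoic acid | C/C=C(/C)C(=O)O | starting material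
23 | angelic 2,4,6-trichlorobenzoic anhydride | C/C=C(/C)C(=O)OC(=O)c1c(Cl)cc(Cl)cc1Cl | intermediate
24 | S-ethyl 2α,3α-bis(angeloyloxy)-17-oxo-13,14,15,16-tetranorlabd-7-ene-12-thioate | C/C=C(/C)C(=O)O[C@@H]1[C@H](OC(=O)/C(C)=C\C)C[C@]2(C)[C@@H](CC(=O)SCC)C(C=O)=CC[C@H]2C1(C)C | intermediate
25 | methyl but-2-ynoate | CC#CC(=O)OC | starting material
26 | methyl (2Z)-3-(tributylstannyl)but-2-enoate | CCCC[Sn](CCCC)(CCCC)/C(C)=C\C(=O)OC | intermediate
27 | methyl (13Z)-2α,3α-bis(angeloyloxy)-12,17-dioxolabda-7,13-dien-15-oate | C/C=C(/C)C(=O)O[C@@H]1[C@H](OC(=O)/C(C)=C\C)C[C@]2(C)[C@@H](CC(=O)/C(C)=C\C(=O)OC)C(C=O)=CC[C@H]2C1(C)C | target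

**Step count and risks**

Total step count: 16. Longest linear sequence: 14 (steps 1–7, 9–14 and 16).

Steps most likely to fail:

Step 12 (labelled). Three things may go wrong:
- The aluminium-bound dienal may be consumed by intermolecular 1,2-addition or oligomerisation before the hindered C5–C10 bond forms.
- The Lewis acid may open the acetonide.
- Ring closure may run with poor endo/exo control and lead to a cis ring fusion.

The fallback uses known reaction types, sets out from 9 and comes back at 21. Palladium-catalysed silylation of the allylic acetate 9 with hexamethyldisilane (Pd(dba)2, LiCl, DMF) gives the (E)-allyltrimethylsilane F1. Cross-metathesis with 15 and Wittig reaction with 17, as in steps 10 and 11, give the allylsilane enal F2 and the allylsilane dienal F3. An intramolecular Hosomi–Sakurai 1,6-addition (EtAlCl2, CH2Cl2, −78 °C, then DBU), known for allylsilanes and conjugated dienones, forms C5–C10 and closes ring A alone to the vinylcyclohexane enal F4. Cross-metathesis of its C9 vinyl group with S-ethyl thioacrylate gives the enethioate F5. A phosphine-catalysed intramolecular Rauhut–Currier reaction (PBu3, tert-amyl alcohol) joins C8 to C9 and gives the acetonide thioester F6. Aqueous TFA then gives 21.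

Step 16. Transmetalation from the electron-poor stannane may be slow, which leaves room for protodestannylation. The phosphine may also add reversibly to the new ene-dicarbonyl unit and cause Z to E isomerisation. The fallback sets out from 24 and comes back at 27, and changes the acyl partner and the activation mode. Silver-assisted hydrolysis of the thioester (AgNO3, 2,6-lutidine, THF/H2O) gives the carboxylic acid F7. 1-Chloro-N,N,2-trimethylprop-1-en-1-amine converts it under neutral conditions into the acid chloride F8. A classical Stille acylation with 26 (PdCl2(MeCN)2, no phosphine, no copper salt, rt) then gives 27.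

Step 10. The catalyst may be deactivated by sulfur chelation, initiation at the neopentyl-type vinyl group may be sluggish, and crotonaldehyde may be used up by self-metathesis. The fallback sets out from 14 and comes back at 18, and replaces metathesis plus Wittig reaction by one Heck vinylation with (E)-3-iodoprop-2-enal (Pd(OAc)2, K2CO3, Bu4NCl, DMF, 40 °C). Because C4 is quaternary, β-hydride elimination can only give the conjugated E,E-dienal, and no new compound (F0) is made.

**Further compounds**

F1 | step 12 | (E)-allyltrimethylsilane from 9 | C=CC(C)(C)[C@@H]1OC(C)(C)O[C@@H]1C/C(C)=C/C[Si](C)(C)C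
F2 | step 12 | allylsilane enal | O=C/C=C/C(C)(C)[C@@H]1OC(C)(C)O[C@@H]1C/C(C)=C/C[Si](C)(C)C
F3 | step 12 | allylsilane dienal | O=C/C=C/C=C/C(C)(C)[C@@H]1OC(C)(C)O[C@@H]1C/C(C)=C/C[Si](C)(C)C
F4 | step 12 | vinylcyclohexane enal (ring A closed, 10-vinyl, 5-(4-oxobut-2-enyl)) | CC1(C)O[C@@H]2[C@H](O1)C[C@](C)(C=C)[C@@H](C/C=C/C=O)C2(C)C
F5 | step 12 | enethioate from F4 | CC1(C)O[C@@H]2[C@H](O1)C[C@](C)(/C=C/C(=O)SCC)[C@@H](C/C=C/C=O)C2(C)C
F6 | step 12 | acetonide of 21 | CC1(C)O[C@@H]2[C@H](O1)C[C@]3(C)[C@@H](CC(=O)SCC)C(C=O)=CC[C@H]3C2(C)C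
F7 | step 16 | 2α,3α-bis(angeloyloxy)-17-oxo-13,14,15,16-tetranorlabd-7-en-12-oic acid | C/C=C(/C)C(=O)O[C@@H]1[C@H](OC(=O)/C(C)=C\C)C[C@]2(C)[C@@H](CC(=O)O)C(C=O)=CC[C@H]2C1(C)C
F8 | step 16 | acid chloride of F7 | C/C=C(/C)C(=O)O[C@@H]1[C@H](OC(=O)/C(C)=C\C)C[C@]2(C)[C@@H](CC(=O)Cl)C(C=O)=CC[C@H]2C1(C)C
F0 | step 10 | none | none
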